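**Plan**

1. Retrosynthesis: the ring A epoxide C–O bonds are cut last, then the exocyclic methylene carbon (Wittig), then the bond between the ring A CH and the linking CH2 (allyl cation plus silyl enol ether). This leaves a (4S)-p-menthadienol from (S)-limonene oxide and a ring B methyl ketone.
2. Ring B is cut at two ring bonds, CH(acyl)–CH2 and C(OH)(CH3)–CHBr, back to methyl vinyl ketone and 3-acetyl-4-oxopentanal.
3. Enabling feature: in ring B the carbinol carbon with its CH3 and the two ring CH2 groups beside it are the carbons of methyl vinyl ketone; the CHBr carbon sits where an acyloin carbonyl (an aldehyde carbon) can be; the side-chain CH, 1,3 to it, is a 1,3-diketone carbon.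
4. Forward order: ring B by Michael/benzoin annulation, CHBr by anti reduction and SN2 inversion on a cyclic sulfate; ring A allylic alcohol; union by cation capture; methylenation; epoxidation of ring A last.
5. Stereochemistry: the carbinol carbon comes from the chiral carbene; CHBr is relayed from it; the acyl-bearing CH is set by equilibration; ring A comes from (S)-limonene, trans capture of the cation and catalyst-controlled epoxidation.

Key step: step 2

Remark on the chemistry: commercial (S)-limonene 1,2-oxide is a cis/trans mixture, and the trans isomer is the component that opens at the secondary carbon in step 6, so the route is drawn for it; 3-allylpentane-2,4-dione is taken as a catalogue compound.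

**Route**

Step 1
Reactants: 1 3-(prop-2-en-1-yl)pentane-2,4-dione
Product: 3 3-acetyl-4-oxopentanal, via ozonide 2 (not isolated)
Conditions: O3, CH2Cl2, −78 °C; then Me2S, −78 °C to rt
Reagents that add atoms: ozone, [O-][O+]=O
Why: Ozonolysis of the terminal allyl alkene with reductive work-up should cleave only that C=C bond and give the aldehyde, which is used crude because it can close to a hemiacetal; no stereocentre is formed.

Step 2
Reactants: 3 3-acetyl-4-oxopentanal; 4 but-3-en-2-one (methyl vinyl ketone)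
Product: 6 (2S)-5,5-diacetyl-2-hydroxy-2-methylcyclohexan-1-one, via 3,3-diacetyl-6-oxoheptanal 5 (not isolated)
Conditions: DBU (10 mol %), CH2Cl2, 0 °C, slow addition of 4; when 4 is consumed, (5aS,10bR)-2-(pentafluorophenyl)-5a,10b-dihydro-4H,6H-indeno[2,1-b][1,2,4]triazolo[4,3-d][1,4]oxazin-2-ium tetrafluoroborate (10 mol %), rt
Reagents that add atoms: none
Why: DBU forms the enolate of the 1,3-diketone CH of 3, which adds to the β-carbon of 4 (Michael addition) to give 5, and the triazolylidene then turns the aldehyde of 5 into a Breslow intermediate whose acyl-anion carbon attacks the methyl ketone and is released (intramolecular crossed benzoin), so the ring CH2–C(quaternary) bond and the C(=O)–C(OH)CH3 bond are made in one flask. The closest known reaction type is the base/carbene Michael–crossed-benzoin cascade that gives α-hydroxy cycloalkanones, together with the enantioselective aldehyde–ketone benzoin cyclisation. The ring closes in the 6-exo-trig mode, the acyl-anion carbon adding to a ketone carbon whose oxygen stays outside the new ring. The single new stereocentre, the carbinol carbon, is set by the chiral triazolylidene, which selects the face of the ketone in the hydrogen-bonded addition transition state; the quaternary diacetyl carbon is achiral, so there is no substrate bias, and the catalyst antipode is assigned by analogy for the S ketol (the mirror-image salt would give the enantiomer). The step needs the acyl anion to take the 1,6-related methyl ketone only: the geminal acetyls could close only a four-membered ring, the vinyl ketone (a Stetter acceptor) is used up before the carbene is added, and the quaternary carbon beside the aldehyde CH2 favours closure (Thorpe–Ingold) and cannot enolise.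

Step 3
Reactants: 6 (2S)-5,5-diacetyl-2-hydroxy-2-methylcyclohexan-1-one
Product: 8 1-[(3S,4S)-3,4-dihydroxy-4-methylcyclohexyl]ethan-1-one (both epimers at the acetyl-bearing carbon), via gem-diacetyl trans-diol 7 (not isolated)
Conditions: Me4NBH(OAc)3, MeCN–AcOH (1:1), −25 °C; aqueous work-up, then NaOMe (0.2 equiv), MeOH, 0 °C to rt
Reagents that add atoms: none
Why: Hydroxyl-directed triacetoxyborohydride reduction (Evans–Saksena type) should deliver hydride from the tertiary alkoxyborohydride to the ketone face syn to the C–O bond, giving the trans diol while leaving the remote acetyls alone, and methoxide retro-Claisen cleavage of the non-enolisable 1,3-diketone then removes one acetyl to leave an epimerisable CH.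

Step 4
Reactants: 8 1-[(3S,4S)-3,4-dihydroxy-4-methylcyclohexyl]ethan-1-one
Product: 10 1-[(3aS,6S,7aS)-3a-methyl-2,2-dioxidohexahydro-1,3,2-benzodioxathiol-6-yl]ethan-1-one (trans-fused cyclic sulfate; acetyl equatorial), via cyclic sulfite 9 (not isolated)
Conditions: SOCl2, Et3N, CH2Cl2, 0 °C; DBU (0.2 equiv), rt; then RuCl3·xH2O (1 mol %), NaIO4, MeCN–H2O, 0 °C
Reagents that add atoms: thionyl chloride, O=S(Cl)Cl; sodium periodate, [Na+].[O-]I(=O)(=O)=O
Why: Cyclic sulfite formation and ruthenium tetroxide oxidation (cyclic sulfate synthesis) tie both oxygens into a trans-fused ring that locks the chair with the oxygens equatorial, so DBU should equilibrate the acetyl-bearing carbon of the sulfite to the equatorial epimer, which leaves an axial hydrogen on the face that bromide must use in step 5.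

Step 5
Reactants: 10 trans-fused cyclic sulfate
Product: 13 1-[(1R,3R,4S)-3-bromo-4-hydroxy-4-methylcyclohexyl]ethan-1-one, via lithium bromo sulfate 11 (not isolated), via trans-acetyl bromohydrin 12 (not isolated)
Conditions: LiBr, THF, rt; H2SO4 (cat.), H2O (1.5 equiv), THF, rt; then K2CO3, MeOH, rt
Reagents that add atoms: lithium bromide, [Li+].[Br-]
Why: Bromide should open the cyclic sulfate by SN2 attack at the secondary carbon with inversion (Br cis to the tertiary oxygen), S–O hydrolysis of the tertiary sulfate monoester leaves the carbinol carbon untouched, and base equilibration of the acetyl-bearing carbon should favour the epimer with acetyl, Br and CH3 equatorial and OH axial, the minor epimer being separable and recyclable.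

Step 6
Reactants: 14 (1R,2S,4S)-limonene 1,2-oxide (trans isomer)
Product: 16 (1R,4S)-1-methyl-4-(prop-1-en-2-yl)cyclohex-2-en-1-ol, via hydroxy selenide 15 (not isolated)
Conditions: (PhSe)2, NaBH4, EtOH, reflux; then 30% H2O2, THF, 0 °C to rt
Reagents that add atoms: none
Why: Benzeneselenolate should open the trans epoxide by trans-diaxial SN2 attack at the secondary carbon, and selenoxide syn elimination can then only run toward the ring CH2, giving the tertiary allylic alcohol with the (4S) centre untouched.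

Step 7
Reactants: 13 1-[(1R,3R,4S)-3-bromo-4-hydroxy-4-methylcyclohexyl]ethan-1-one
Product: 17 trimethyl({1-[(1R,3R,4S)-3-bromo-4-methyl-4-(trimethylsilyloxy)cyclohexyl]ethenyl}oxy)silane
Conditions: LiN(iPr)2 (2.3 equiv), Me3SiCl (3 equiv), THF, −78 °C (internal quench), then 0 °C
Reagents that add atoms: chlorotrimethylsilane, C[Si](C)(C)Cl
Why: Kinetic deprotonation at the CH3 of the methyl ketone with in situ silylation should give the less substituted silyl enol ether and the tertiary silyl ether, the cis bromohydrin alkoxide being unable to close to an epoxide, with no stereocentre touched.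

Step 8
Reactants: 16 (1R,4S)-1-methyl-4-(prop-1-en-2-yl)cyclohex-2-en-1-ol; 17 bis-silyl enol ether
Product: 18 1-[(1R,3R,4S)-3-bromo-4-methyl-4-(trimethylsilyloxy)cyclohexyl]-2-[(1S,6S)-3-methyl-6-(prop-1-en-2-yl)cyclohex-2-en-1-yl]ethan-1-one
Conditions: Me3SiOTf (10 mol %), CH2Cl2, −78 °C; Et3N quench
Reagents that add atoms: none
Why: Me3SiOTf should ionise the tertiary allylic alcohol to the p-menthadienyl cation, which the silyl enol ether captures at the less hindered secondary terminus anti to the neighbouring isopropenyl group (SN1 allylation of a silyl enol ether, Mukaiyama type), setting the trans 1,6-relationship of ring A.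

Step 9
Reactants: 18 coupled ketone
Product: 20 (1S,2R,4R)-2-bromo-1-methyl-4-{3-[(1S,6S)-3-methyl-6-(prop-1-en-2-yl)cyclohex-2-en-1-yl]prop-1-en-2-yl}cyclohexan-1-ol, via silyl ether 19 (not isolated)
Conditions: Ph3PCH3Br, KOtBu, THF, 0 °C to rt; then 1 M HCl, THF, 0 °C
Reagents that add atoms: methyltriphenylphosphonium bromide, C[P+](c1ccccc1)(c1ccccc1)c1ccccc1.[Br-]
Why: Wittig methylenation should convert the ketone into the 1,1-disubstituted alkene without disturbing the adjacent stereocentre, which is already the thermodynamic one, and dilute acid then removes the tertiary trimethylsilyl ether that kept the bromohydrin from forming an alkoxide.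

Step 10
Reactants: 20 triene bromohydrin
Product: 21 (1S,2R,4R)-2-bromo-1-methyl-4-{3-[(1R,2R,3S,6S)-6-methyl-3-(prop-1-en-2-yl)-7-oxabicyclo[4.1.0]heptan-2-yl]prop-1-en-2-yl}cyclohexan-1-ol (target)
Conditions: 1,2:4,5-di-O-isopropylidene-β-D-erythro-2,3-hexodiulo-2,6-pyranose (0.3 equiv), Oxone (2KHSO5·KHSO4·K2SO4), K2CO3, Bu4NHSO4, MeCN–CH2(OMe)2–aq. Na2B4O7 buffer, 0 °C
Reagents that add atoms: potassium peroxymonosulfate (Oxone), [K+].[O-]S(=O)(=O)OO
Why: Shi epoxidation should oxidise the electron-rich trisubstituted ring alkene in preference to the two 1,1-disubstituted alkenes and, through the spiro transition state of the D-fructose-derived dioxirane (the sense that gives R,R epoxides from 1-substituted cyclohexenes), deliver oxygen to the face syn to the side-chain CH2 and anti to the isopropenyl group.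

**Compound list**

1 | 3-(prop-2-en-1-yl)pentane-2,4-dione | CC(=O)C(CC=C)C(C)=O | starting material
2 | 3-[(1,2,4-trioxolan-3-yl)methyl]pentane-2,4-dione (ozonide) | CC(=O)C(CC1OCOO1)C(C)=O | intermediate
3 | 3-acetyl-4-oxopentanal | CC(=O)C(CC=O)C(C)=O | intermediate
4 | but-3-en-2-one (methyl vinyl ketone) | C=CC(C)=O | starting material
5 | 3,3-diacetyl-6-oxoheptanal | CC(=O)CCC(CC=O)(C(C)=O)C(C)=O | intermediate
6 | (2S)-5,5-diacetyl-2-hydroxy-2-methylcyclohexan-1-one | CC(=O)C1(C(C)=O)CC[C@](C)(O)C(=O)C1 | intermediate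
7 | 1,1'-[(3S,4S)-3,4-dihydroxy-4-methylcyclohexane-1,1-diyl]di(ethan-1-one) | CC(=O)C1(C(C)=O)CC[C@](C)(O)[C@@H](O)C1 | intermediate
8 | 1-[(3S,4S)-3,4-dihydroxy-4-methylcyclohexyl]ethan-1-one (both epimers at the acetyl-bearing carbon) | CC(=O)C1CC[C@](C)(O)[C@@H](O)C1 | intermediate
9 | 1-[(3aS,6S,7aS)-3a-methyl-2-oxidohexahydro-1,3,2-benzodioxathiol-6-yl]ethan-1-one (cyclic sulfite, either configuration at sulfur) | CC(=O)[C@H]1CC[C@]2(C)OS(=O)O[C@H]2C1 | intermediate
10 | 1-[(3aS,6S,7aS)-3a-methyl-2,2-dioxidohexahydro-1,3,2-benzodioxathiol-6-yl]ethan-1-one (cyclic sulfate) | CC(=O)[C@H]1CC[C@]2(C)OS(=O)(=O)O[C@H]2C1 | intermediate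
11 | lithium (1S,2R,4S)-4-acetyl-2-bromo-1-methylcyclohexyl sulfate | CC(=O)[C@H]1CC[C@](C)(OS(=O)(=O)[O-])[C@H](Br)C1.[Li+] | intermediate
12 | 1-[(1S,3R,4S)-3-bromo-4-hydroxy-4-methylcyclohexyl]ethan-1-one | CC(=O)[C@H]1CC[C@](C)(O)[C@H](Br)C1 | intermediate
13 | 1-[(1R,3R,4S)-3-bromo-4-hydroxy-4-methylcyclohexyl]ethan-1-one | CC(=O)[C@@H]1CC[C@](C)(O)[C@H](Br)C1 | intermediate
14 | (1R,2S,4S)-limonene 1,2-oxide, trans [(1R,4S,6S)-1-methyl-4-(prop-1-en-2-yl)-7-oxabicyclo[4.1.0]heptane] | CC(=C)[C@H]1CC[C@@]2(C)O[C@H]2C1 | starting material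
15 | (1R,2R,4S)-1-methyl-2-(phenylselanyl)-4-(prop-1-en-2-yl)cyclohexan-1-ol | CC(=C)[C@H]1CC[C@@](C)(O)[C@H]([Se]c2ccccc2)C1 | intermediate
16 | (1R,4S)-1-methyl-4-(prop-1-en-2-yl)cyclohex-2-en-1-ol | C[C@]1(O)C=C[C@@H](C(=C)C)CC1 | intermediate
17 | trimethyl({1-[(1R,3R,4S)-3-bromo-4-methyl-4-(trimethylsilyloxy)cyclohexyl]ethenyl}oxy)silane | C=C(O[Si](C)(C)C)[C@@H]1CC[C@](C)(O[Si](C)(C)C)[C@H](Br)C1 | intermediate
18 | 1-[(1R,3R,4S)-3-bromo-4-methyl-4-(trimethylsilyloxy)cyclohexyl]-2-[(1S,6S)-3-methyl-6-(prop-1-en-2-yl)cyclohex-2-en-1-yl]ethan-1-one | O=C(C[C@@H]1[C@@H](C(=C)C)CCC(C)=C1)[C@@H]1CC[C@](C)(O[Si](C)(C)C)[C@H](Br)C1 | intermediate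
19 | {[(1S,2R,4R)-2-bromo-1-methyl-4-{3-[(1S,6S)-3-methyl-6-(prop-1-en-2-yl)cyclohex-2-en-1-yl]prop-1-en-2-yl}cyclohexyl]oxy}trimethylsilane | C=C(C[C@@H]1[C@@H](C(=C)C)CCC(C)=C1)[C@@H]1CC[C@](C)(O[Si](C)(C)C)[C@H](Br)C1 | intermediate
20 | (1S,2R,4R)-2-bromo-1-methyl-4-{3-[(1S,6S)-3-methyl-6-(prop-1-en-2-yl)cyclohex-2-en-1-yl]prop-1-en-2-yl}cyclohexan-1-ol | C=C(C[C@@H]1[C@@H](C(=C)C)CCC(C)=C1)[C@@H]1CC[C@](C)(O)[C@H](Br)C1 | intermediate
21 | (1S,2R,4R)-2-bromo-1-methyl-4-{3-[(1R,2R,3S,6S)-6-methyl-3-(prop-1-en-2-yl)-7-oxabicyclo[4.1.0]heptan-2-yl]prop-1-en-2-yl}cyclohexan-1-ol | C=C(C[C@@H]1[C@@H](C(=C)C)CC[C@]2(C)O[C@H]12)[C@@H]1CC[C@](C)(O)[C@H](Br)C1 | target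

**Count and risks**

Total steps: 10. Longest linear sequence: 9 (steps 1–5, then 7–10); step 6 is the one-step side branch.

Steps most likely to fail:

Step 2. The aldehyde may be consumed by aldol or Stetter-type pathways before the benzoin closure, or the carbene may induce the carbinol carbon poorly. The fallback sets out from 4 and comes back at 8. A Diels–Alder reaction of 4 with isoprene (AlCl3, CH2Cl2) would give 1-(4-methylcyclohex-3-en-1-yl)ethan-1-one F1, whose only stereocentre is the epimerisable acyl carbon. Shi epoxidation with the enantiomer of the ketone of step 10 (1,2:4,5-di-O-isopropylidene-β-L-erythro-2,3-hexodiulo-2,6-pyranose) would then set the epoxide under catalyst control and give 1-[(1S,6R)-6-methyl-7-oxabicyclo[4.1.0]heptan-3-yl]ethan-1-one F2 as acyl epimers. Dilute HClO4 in aqueous THF would open it with inversion at the tertiary carbon to the trans diol 8.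

Step 5. The tertiary sulfate monoester may ionise during acid hydrolysis, which would scramble the carbinol carbon through a bromonium ion, or the substitution beside the fully substituted carbon may be slow and lose out to elimination. The fallback sets out from 8 and comes back at 13. Acid-catalysed ketalisation (camphorsulfonic acid, HC(OMe)3, MeOH) equilibrates the acyl carbon through the enol ether, and only the epimer cis to the tertiary OH can close, giving the bridged ketal (1S,4R,6S)-3-methoxy-1,3-dimethyl-2-oxabicyclo[2.2.2]octan-6-ol F3. Tf2O and pyridine would give (1S,4R,6S)-3-methoxy-1,3-dimethyl-2-oxabicyclo[2.2.2]octan-6-yl trifluoromethanesulfonate F4. Bu4NBr in toluene would displace it from the side of the oxygen bridge, where neither anti elimination nor epoxide closure is possible, to give (1S,4R,6R)-6-bromo-3-methoxy-1,3-dimethyl-2-oxabicyclo[2.2.2]octane F5. Aqueous HCl in THF would release 13 with the acyl group already cis.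

Step 10. The bulky dioxirane may show poor facial selectivity on the face that carries the side chain, or the 1,1-disubstituted alkenes may be epoxidised as well. The fallback sets out from 18 and comes back at 21. NaBH4 would give 1-[(1R,3R,4S)-3-bromo-4-methyl-4-(trimethylsilyloxy)cyclohexyl]-2-[(1S,6S)-3-methyl-6-(prop-1-en-2-yl)cyclohex-2-en-1-yl]ethan-1-ol F6 as both carbinol epimers. VO(acac)2 with t-BuOOH would then deliver oxygen from the bishomoallylic hydroxyl to the ring A alkene on the side-chain face, giving the epoxy alcohol 1-[(1R,3R,4S)-3-bromo-4-methyl-4-(trimethylsilyloxy)cyclohexyl]-2-[(1R,2R,3S,6S)-6-methyl-3-(prop-1-en-2-yl)-7-oxabicyclo[4.1.0]heptan-2-yl]ethan-1-ol F7. Dess–Martin periodinane would give the epoxy ketone 1-[(1R,3R,4S)-3-bromo-4-methyl-4-(trimethylsilyloxy)cyclohexyl]-2-[(1R,2R,3S,6S)-6-methyl-3-(prop-1-en-2-yl)-7-oxabicyclo[4.1.0]heptan-2-yl]ethan-1-one F8. Methylenation with Ph3P=CH2 at low temperature would give the trimethylsilyl ether of the target F9, and Bu4NF would free 21.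

**Further compounds**

F1 | step 2 | 1-(4-methylcyclohex-3-en-1-yl)ethan-1-one | CC(=O)C1CCC(C)=CC1
F2 | step 2 | 1-[(1S,6R)-6-methyl-7-oxabicyclo[4.1.0]heptan-3-yl]ethan-1-one | CC(=O)C1CC[C@@]2(C)O[C@H]2C1
F3 | step 5 | (1S,4R,6S)-3-methoxy-1,3-dimethyl-2-oxabicyclo[2.2.2]octan-6-ol | COC1(C)O[C@@]2(C)CC[C@@H]1C[C@@H]2O
F4 | step 5 | (1S,4R,6S)-3-methoxy-1,3-dimethyl-2-oxabicyclo[2.2.2]octan-6-yl trifluoromethanesulfonate | COC1(C)O[C@@]2(C)CC[C@@H]1C[C@@H]2OS(=O)(=O)C(F)(F)F
F5 | step 5 | (1S,4R,6R)-6-bromo-3-methoxy-1,3-dimethyl-2-oxabicyclo[2.2.2]octane | COC1(C)O[C@@]2(C)CC[C@@H]1C[C@H]2Br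
F6 | step 10 | 1-[(1R,3R,4S)-3-bromo-4-methyl-4-(trimethylsilyloxy)cyclohexyl]-2-[(1S,6S)-3-methyl-6-(prop-1-en-2-yl)cyclohex-2-en-1-yl]ethan-1-ol | OC(C[C@@H]1[C@@H](C(=C)C)CCC(C)=C1)[C@@H]1CC[C@](C)(O[Si](C)(C)C)[C@H](Br)C1
F7 | step 10 | 1-[(1R,3R,4S)-3-bromo-4-methyl-4-(trimethylsilyloxy)cyclohexyl]-2-[(1R,2R,3S,6S)-6-methyl-3-(prop-1-en-2-yl)-7-oxabicyclo[4.1.0]heptan-2-yl]ethan-1-ol | OC(C[C@@H]1[C@@H](C(=C)C)CC[C@]2(C)O[C@H]12)[C@@H]1CC[C@](C)(O[Si](C)(C)C)[C@H](Br)C1
F8 | step 10 | 1-[(1R,3R,4S)-3-bromo-4-methyl-4-(trimethylsilyloxy)cyclohexyl]-2-[(1R,2R,3S,6S)-6-methyl-3-(prop-1-en-2-yl)-7-oxabicyclo[4.1.0]heptan-2-yl]ethan-1-one | O=C(C[C@@H]1[C@@H](C(=C)C)CC[C@]2(C)O[C@H]12)[C@@H]1CC[C@](C)(O[Si](C)(C)C)[C@H](Br)C1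
F9 | step 10 | {[(1S,2R,4R)-2-bromo-1-methyl-4-{3-[(1R,2R,3S,6S)-6-methyl-3-(prop-1-en-2-yl)-7-oxabicyclo[4.1.0]heptan-2-yl]prop-1-en-2-yl}cyclohexyl]oxy}trimethylsilane | C=C(C[C@@H]1[C@@H](C(=C)C)CC[C@]2(C)O[C@H]12)[C@@H]1CC[C@](C)(O[Si](C)(C)C)[C@H](Br)C1
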